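Amounts first: amber held 1.92 M of partner on 0.48 M of starting material, and the earlier gamma run held 1.7 M on the same charge.

common to all: starting material 0.48 M
- epsilon: partner 0.26 M; run made earlier
- gamma: partner 1.7 M; run made earlier
- teal: partner 0.960 M; time 3.0 min
- amber: partner 1.92 M; time 3.0 min
- blue: partner 0.384 M; time 3.0 min

- epsilon (time / min: bis adduct / %, mono adduct / %): 0.500: 3.2, 1.4; 1.00: 3.4, 0.3; 1.50: 3.8, 0.3; 2.00: 3.1, 0.1; 2.50: 3.5, 0; 3.00: 3.7, 0
- gamma (time / min: bis adduct / %, mono adduct / %): 0.500: 93.9, 0.3; 1.00: 95.8, 0; 1.50: 96.2, 0; 2.00: 96.1, 0; 2.50: 96.6, 0; 3.00: 96.1, 0

(scatter of a reading: 0.3 percentage points)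



- which of these holds the largest part of the starting material at the end of teal (starting material / other mono adduct / mono adduct / bis adduct)
- which of these holds the largest part of the starting material at the end of amber (starting material / other mono adduct / mono adduct / bis adduct)
- which of these holds the largest part of the starting material at the end of blue (starting material / other mono adduct / mono adduct / bis adduct)
- amount of bis adduct at the end of amber, in percent of the starting material charged

In gamma the bis adduct stood level from 1.50 min on, at a mean reading of 96.2%, with mono adduct at 0%, so that run fell short by 3.75%. I assumed that this shortfall shrinks in inverse proportion to the partner charge less the starting material charge, the partner standing once each starting material has taken one. In gamma the shortfall times that partner read 0.0457 M, and I called this the loss constant, a kind of selectivity factor. For amber it gave a shortfall of 3.18%, so 96.8% of bis adduct. It gave nothing for blue, where partner stood below the starting material charge.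

The forecast named bis adduct for teal, bis adduct for amber and other mono adduct for blue, with 96.9% of bis adduct in amber, close to my figure. Its ground was this: “bis is flat at about 96% despite excess partner, which suggests equilibrium with about 4% other mono adduct”.

The flasks gave bis adduct for teal, bis adduct for amber and other mono adduct for blue, with 96.7% of bis adduct in amber, so the forecast held.

    starting material + partner → mono adduct (k = 0.935 M⁻¹ s⁻¹)
    starting material + partner → other mono adduct (k = 1.34 M⁻¹ s⁻¹)
    partner + mono adduct → bis adduct (k = 0.910 M⁻¹ s⁻¹)
    partner + other mono adduct → bis adduct (k = 0.131 M⁻¹ s⁻¹)
    mono adduct → over-reaction product (k = 0.107 s⁻¹)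

In amber the missing 3.25% stood as over-reaction product, with other mono adduct at 0%. That amount times the same partner gives 0.0468 M, against my 0.0457 M. Amber had come to rest: bis adduct stood at 96.7% at 1.50 min and at 96.7% at 30.0 min, and ten times the time made no difference, with 51% of the partner still unbound.

On a neighbour of amber with 0.77 M of partner, the loss constant gives 15.8% lost. That flask gave 14.0% of over-reaction product, beside 26.3% of other mono adduct and 59.6% of bis adduct.

(The data are calculated with constants of no real substance; noise was put on by code.)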